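In a closed flask a charged monomer molecule cannot vanish: it stays free, sits in a chain, or has gone a third way, so the gap below the charge in any run counts that third way.

| flask | free monomer | protic impurity | pre-initiator | stray impurity | remark | time |
|---|---|---|---|---|---|---|
| south-west | 0.15 M | 0.020 M | 5 mol% | 4.6 mM | run made earlier |  |
| flask | 0.10 M | 0.0200 M | 5 mol% | 4.6 mM |  | 6.0 h |

south-west run (percent of the free monomer charged)

| time / min | monomer in chains / % | free monomer / % |
|---|---|---|
| 8.00 | 0 | 94.1 |
| 20.0 | 2.4 | 88.3 |
| 50.0 | 10.9 | 76.8 |
| 120 | 36.9 | 49.7 |

(readings scatter by 0.3 percentage points)

- the average divides the monomer in chains by the number of chains begun, living and dead together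
- the earlier runs were read with a standard deviation of 0.3 percentage points
- the earlier runs do not show the number of chains; that part of a forecast is a guess
- no earlier run changes the charge of pre-initiator; that part of a forecast is a guess

- average number of monomer units in a chain (chains begun, living or dead) at 6.0 h
- part of the free monomer that has reacted at 6.0 h

In the south-west run the gap at 120 min is 13.4 %, and protic impurity over free monomer as charged is 13.3 %. So we follow one monomer molecule to its first fork and read that each protic impurity takes one. For this flask the protic share s, the part of the charged free monomer lost that way, is 20.0 %.

Two extreme versions can be solved in the head. With no chains, c equals s; with chains taking the rest, c is 100%. The south-west run, with the same 4.6 mM of stray impurity but 7.50 mM of pre-initiator against 5.00 mM in this flask, held 36.9 % in chains at 120 min, so we expect chains in this flask too and place it above the first. The south-west chains rose from 10.9 % to 36.9 % over the last two readings, so that run shows no end point and we cannot read from it how far below the second this flask stands. We commit to c as s plus a chain share between these limits; dp stays a guess, as no run shows the number of chains.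

The forecast gives dp 35 and c 42 %, “leaving about 0.4 mM active”.

The flask gives dp 31.6 and c 51.4 %.

    monomer in chains + living end → free monomer + living end, rate k1*[living end] as long as [monomer in chains] is above zero (k = 47.0 h⁻¹)
    pre-initiator → initiator (k = 0.330 h⁻¹)
    free monomer + initiator → living end + monomer in chains (k = 93.0 L mol⁻¹ h⁻¹)
    free monomer + living end → monomer in chains + living end, rate k4*[living end]*[free monomer] (k = 980 L mol⁻¹ h⁻¹)
    initiator + stray impurity → spent initiator (k = 7700 L mol⁻¹ h⁻¹)
    protic impurity + free monomer → quenched substrate (k = 24.0 L mol⁻¹ h⁻¹)

Of that c, quenched substrate holds 20.0 %, equal to s, and chains hold 31.4 %. The free monomer left, 48.6 mM, stands near the ratio of back to forward constants, 48.0 mM. The same reckoning on the neighbouring flask charged with 0.40 M of free monomer gives s = 5.00 %, and that flask holds 5.00 % quenched substrate and 83.0 % in chains, with 12.0 % free, which is 48.0 mM.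

The data stem from a simulated flask with constants of no real substance, noise included.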